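The target is cut at both benzylic CH2–CH= bonds that flank the C4 methoxy group of the benzene ring, which leads back to one symmetrical 3,5-bis(bromomethyl)anisate. The decisive union makes C1'–C2' of the C10 arm. On the C2'=C3' alkene, the benzylic carbon C1' and the C3' methyl are cis, the pattern left by a syn addition to a terminal alkyne. In one flask, zirconium-catalysed methylalumination of an (S)-propargylic silyl ether installs the C3' methyl and fixes the E geometry. Palladium-catalysed coupling of the resulting alkenylalane with the benzylic bromide then forges C1'–C2'. The precursor is thus a methyl-less C8 enyne. One fluoride treatment finally unmasks both alcohols and the acid.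

Key step: step 8

Locants: ring C1 bears the carboxyl group, C4 the methoxy group, C3 the C10 arm (C1'–C8') and C5 the C5 arm (C1''–C4''). The centre written [C@@H] in the target is C4' and has the S configuration.

Step 1
Reactants: 1 4-methoxy-3,5-dimethylbenzoic acid; 2 2-(trimethylsilyl)ethanol
Product: 3 2-(trimethylsilyl)ethyl 4-methoxy-3,5-dimethylbenzoate
Conditions: DCC (1.1 equiv), DMAP (cat.), CH2Cl2, 0 °C to rt
Reagents that add atoms: none
Why: Steglich esterification of an unhindered benzoic acid installs an ester that fluoride can later remove together with the silyl ethers.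

Step 2
Reactants: 3 2-(trimethylsilyl)ethyl 4-methoxy-3,5-dimethylbenzoate
Product: 4 2-(trimethylsilyl)ethyl 3,5-bis(bromomethyl)-4-methoxybenzoate
Conditions: NBS (2.1 equiv), AIBN (cat.), PhCF3, reflux
Reagents that add atoms: N-bromosuccinimide O=C1CCC(=O)N1Br
Why: In this Wohl–Ziegler radical bromination the two equivalent benzylic methyl groups carry the only weak C–H bonds, and the free ring positions, meta to the methoxy group and ortho to the ester, should resist nuclear bromination.

Step 3
Reactants: 5 3-(trimethylsilyl)prop-2-ynal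
Product: 7 (S)-1-(trimethylsilyl)hex-5-en-1-yn-3-ol, via borinate 6 (not isolated)
Conditions: (−)-Ipc2B(allyl) (1.2 equiv, 1 M in pentane), Et2O, −78 °C; then HOCH2CH2NH2, rt
Reagents that add atoms: (−)-B-allyldiisopinocampheylborane, the enantiomer derived from (+)-α-pinene C=CCB([C@@H]1C[C@@H]2C[C@H]([C@H]1C)C2(C)C)[C@@H]1C[C@@H]2C[C@H]([C@H]1C)C2(C)C
Why: In the Brown allylboration the closed chair transition state and the isopinocampheyl groups direct the allyl group to the Si face of the ynal, which should set the carbinol carbon as S (alkynyl outranks the allyl CH2), and the non-oxidative ethanolamine work-up spares the C–SiMe3 bond.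

Step 4
Reactants: 7 (S)-1-(trimethylsilyl)hex-5-en-1-yn-3-ol
Product: 8 (S)-tert-butyldimethyl{[1-(trimethylsilyl)hex-5-en-1-yn-3-yl]oxy}silane
Conditions: TBSCl (1.2 equiv), imidazole (2 equiv), DMF, rt
Reagents that add atoms: tert-butyldimethylsilyl chloride CC(C)(C)[Si](C)(C)Cl
Why: Standard O-silylation of a secondary alcohol breaks no bond at the stereocentre and gives an ether that tolerates ruthenium carbenes and aluminium alkyls.

Step 5
Reactants: 8 (S)-tert-butyldimethyl{[1-(trimethylsilyl)hex-5-en-1-yn-3-yl]oxy}silane; 9 2-methylbut-2-ene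
Product: 10 (S)-tert-butyldimethyl{[6-methyl-1-(trimethylsilyl)hept-5-en-1-yn-3-yl]oxy}silane
Conditions: second-generation Grubbs catalyst RuCl2(=CHPh)(PCy3)(H2IMes) (5 mol %), 9 (large excess, co-solvent), CH2Cl2, 40 °C
Reagents that add atoms: none
Why: Olefin cross-metathesis of the terminal alkene with excess 2-methylbut-2-ene transfers an isopropylidene unit with loss of propene, while the silyl cap should keep the alkyne away from the ruthenium carbene.

Step 6
Reactants: 10 (S)-tert-butyldimethyl{[6-methyl-1-(trimethylsilyl)hept-5-en-1-yn-3-yl]oxy}silane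
Product: 11 (S)-tert-butyldimethyl[(6-methylhept-5-en-1-yn-3-yl)oxy]silane
Conditions: K2CO3 (0.2 equiv), MeOH, rt
Reagents that add atoms: none
Why: Base-catalysed methanolysis (protodesilylation) cleaves only the alkynyl C–SiMe3 bond, because the O–TBS ether is stable to K2CO3 in methanol.

Step 7
Reactants: 12 tert-butyldimethyl(prop-2-yn-1-yloxy)silane; 4 2-(trimethylsilyl)ethyl 3,5-bis(bromomethyl)-4-methoxybenzoate
Product: 14 2-(trimethylsilyl)ethyl 3-(bromomethyl)-5-[(2E)-4-(tert-butyldimethylsilyloxy)-3-methylbut-2-en-1-yl]-4-methoxybenzoate, via alkenylalane 13 (not isolated)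
Conditions: 12 (1 equiv), AlMe3 (2 equiv), Cp2ZrCl2 (0.25 equiv), ClCH2CH2Cl, 0 °C to rt; volatiles removed in vacuo; then 4 (3 equiv), Pd(PPh3)4 (5 mol %), THF, rt; unreacted 4 recovered by chromatography
Reagents that add atoms: trimethylaluminium C[Al](C)C
Why: Negishi carboalumination (syn addition, hence E) followed by palladium-catalysed alkenylalane–benzyl bromide coupling builds the C5 arm, and the threefold excess of the cheap, recoverable dibromide 4 over the limiting alane should keep substitution at the second benzylic site minor.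

Step 8
Reactants: 11 (S)-tert-butyldimethyl[(6-methylhept-5-en-1-yn-3-yl)oxy]silane; 14 2-(trimethylsilyl)ethyl 3-(bromomethyl)-5-[(2E)-4-(tert-butyldimethylsilyloxy)-3-methylbut-2-en-1-yl]-4-methoxybenzoate
Product: 16 2-(trimethylsilyl)ethyl 3-[(2E,4S)-4-(tert-butyldimethylsilyloxy)-3,7-dimethylocta-2,6-dien-1-yl]-5-[(2E)-4-(tert-butyldimethylsilyloxy)-3-methylbut-2-en-1-yl]-4-methoxybenzoate, via alkenylalane 15 (not isolated)
Conditions: 11 (1.2 equiv), AlMe3 (2.5 equiv), Cp2ZrCl2 (0.3 equiv), ClCH2CH2Cl, 0 °C to rt; volatiles removed in vacuo; then 14 (1 equiv), Pd(PPh3)4 (5 mol %), THF, rt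
Reagents that add atoms: trimethylaluminium C[Al](C)C
Why: Cp2ZrCl2 and AlMe3 form a chloride-bridged Zr–Al methyl species that adds CH3 and metal syn across the terminal alkyne of 11, CH3 to the internal carbon (future C3') and metal to the terminal carbon (future C2'), and Zr-to-Al exchange gives the (E)-alkenylalane 15; zerovalent palladium then inserts into the benzylic C–Br bond of 14, takes over the alkenyl group from aluminium and reductively eliminates with retention to form C1'–C2'. This is the Negishi carboalumination followed by the known alkenylalane–benzyl halide cross-coupling, the established entry to (E)-3-methylalk-2-enyl arenes. No ring is closed and no stereocentre is created: C4' enters as S with 11 and stays untouched, because neither event breaks a bond at that carbon. The step needs regioselective methylalumination, secured by the terminal alkyne and reinforced by the branched silyloxy carbon beside it, and E geometry, secured by the syn addition and the stereoretentive coupling. It also needs alkenyl rather than methyl transfer, which the faster transmetalation of the sp2 carbon should provide once excess AlMe3 has been stripped off, and chemoselectivity, which holds because 14 has a single benzylic bromide, the trisubstituted alkenes are inert to the Zr/Al reagent, and the ester and silyl ethers tolerate the THF-complexed alane at room temperature.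

Step 9
Reactants: 16 2-(trimethylsilyl)ethyl 3-[(2E,4S)-4-(tert-butyldimethylsilyloxy)-3,7-dimethylocta-2,6-dien-1-yl]-5-[(2E)-4-(tert-butyldimethylsilyloxy)-3-methylbut-2-en-1-yl]-4-methoxybenzoate
Product: 17 3-[(2E,4S)-4-hydroxy-3,7-dimethylocta-2,6-dien-1-yl]-5-[(2E)-4-hydroxy-3-methylbut-2-en-1-yl]-4-methoxybenzoic acid
Conditions: TBAF (5 equiv), THF, rt; cold dilute HCl to pH 4
Reagents that add atoms: none
Why: In this global fluoride deprotection, Si–F bond formation cleaves both TBS ethers and triggers β-fragmentation of the 2-(trimethylsilyl)ethyl ester to ethene and the carboxylate, and the only mildly acidic work-up should not ionise the allylic alcohols, so C4' stays S.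

Compound list
1 | 4-methoxy-3,5-dimethylbenzoic acid | COc1c(C)cc(C(=O)O)cc1C | starting material
2 | 2-(trimethylsilyl)ethanol | OCC[Si](C)(C)C | starting material
3 | 2-(trimethylsilyl)ethyl 4-methoxy-3,5-dimethylbenzoate | COc1c(C)cc(C(=O)OCC[Si](C)(C)C)cc1C | intermediate
4 | 2-(trimethylsilyl)ethyl 3,5-bis(bromomethyl)-4-methoxybenzoate | COc1c(CBr)cc(C(=O)OCC[Si](C)(C)C)cc1CBr | intermediate
5 | 3-(trimethylsilyl)prop-2-ynal | C[Si](C)(C)C#CC=O | starting material
6 | (S)-1-(trimethylsilyl)hex-5-en-1-yn-3-yl diisopinocampheylborinate (not isolated) | C[Si](C)(C)C#C[C@@H](OB([C@@H]1C[C@@H]2C[C@H]([C@H]1C)C2(C)C)[C@@H]1C[C@@H]2C[C@H]([C@H]1C)C2(C)C)CC=C | intermediate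
7 | (S)-1-(trimethylsilyl)hex-5-en-1-yn-3-ol | C[Si](C)(C)C#C[C@@H](O)CC=C | intermediate
8 | (S)-tert-butyldimethyl{[1-(trimethylsilyl)hex-5-en-1-yn-3-yl]oxy}silane | C[Si](C)(C)C#C[C@@H](O[Si](C)(C)C(C)(C)C)CC=C | intermediate
9 | 2-methylbut-2-ene | CC=C(C)C | starting material
10 | (S)-tert-butyldimethyl{[6-methyl-1-(trimethylsilyl)hept-5-en-1-yn-3-yl]oxy}silane | C[Si](C)(C)C#C[C@@H](O[Si](C)(C)C(C)(C)C)CC=C(C)C | intermediate
11 | (S)-tert-butyldimethyl[(6-methylhept-5-en-1-yn-3-yl)oxy]silane | C#C[C@@H](O[Si](C)(C)C(C)(C)C)CC=C(C)C | intermediate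
12 | tert-butyldimethyl(prop-2-yn-1-yloxy)silane | C#CCO[Si](C)(C)C(C)(C)C | starting material
13 | (E)-[3-(tert-butyldimethylsilyloxy)-2-methylprop-1-en-1-yl]dimethylalane (not isolated) | C[Al](C)/C=C(\C)CO[Si](C)(C)C(C)(C)C | intermediate
14 | 2-(trimethylsilyl)ethyl 3-(bromomethyl)-5-[(2E)-4-(tert-butyldimethylsilyloxy)-3-methylbut-2-en-1-yl]-4-methoxybenzoate | COc1c(C/C=C(\C)CO[Si](C)(C)C(C)(C)C)cc(C(=O)OCC[Si](C)(C)C)cc1CBr | intermediate
15 | [(1E,3S)-3-(tert-butyldimethylsilyloxy)-2,6-dimethylhepta-1,5-dien-1-yl]dimethylalane (not isolated) | C[Al](C)/C=C(\C)[C@@H](O[Si](C)(C)C(C)(C)C)CC=C(C)C | intermediate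
16 | 2-(trimethylsilyl)ethyl 3-[(2E,4S)-4-(tert-butyldimethylsilyloxy)-3,7-dimethylocta-2,6-dien-1-yl]-5-[(2E)-4-(tert-butyldimethylsilyloxy)-3-methylbut-2-en-1-yl]-4-methoxybenzoate | COc1c(C/C=C(\C)CO[Si](C)(C)C(C)(C)C)cc(C(=O)OCC[Si](C)(C)C)cc1C/C=C(\C)[C@@H](O[Si](C)(C)C(C)(C)C)CC=C(C)C | intermediate
17 | 3-[(2E,4S)-4-hydroxy-3,7-dimethylocta-2,6-dien-1-yl]-5-[(2E)-4-hydroxy-3-methylbut-2-en-1-yl]-4-methoxybenzoic acid | COc1c(C/C=C(\C)CO)cc(C(=O)O)cc1C/C=C(\C)[C@@H](O)CC=C(C)C | target

Total step count: 9.
Longest linear sequence: 6 steps (steps 3, 4, 5, 6, 8 and 9, from 5).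

Steps most likely to fail

1. Step 8 (key step).
- Risk: methylalumination beside the bulky silyloxy-bearing carbon may be slow or lose regiocontrol. Residual aluminium methyl groups may transfer to the benzylic position or attack the ester.
- Fallback (sets out from 11 and 14, comes back at 16): the two events are separated and the polarity of the union is reversed. Alane 15 is quenched with I2 to give tert-butyl{[(1E,3S)-1-iodo-2,6-dimethylhepta-1,5-dien-3-yl]oxy}dimethylsilane F1, which can be freed from any regioisomer by chromatography. Bromide 14 is converted with Zn dust and LiCl in THF into the benzylic zinc bromide F2. Negishi coupling of F1 with F2 [Pd(OAc)2, SPhos, THF, rt] should give 16 with retention of the E geometry.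

2. Step 7.
- Risk: substitution may go on at the second benzylic bromide, and separating the mono-coupled product from the doubly coupled product and from recovered 4 may be laborious.
- Fallback (sets out from 2 and alane 13, comes back at 14): the two ring positions are made different from the start.
  - Commercial 4-methoxy-3-methylbenzoic acid is brominated ortho to the methoxy group (Br2, AcOH) to 3-bromo-4-methoxy-5-methylbenzoic acid F3.
  - F3 is esterified with 2 (DCC, DMAP) to 2-(trimethylsilyl)ethyl 3-bromo-4-methoxy-5-methylbenzoate F4.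
  - F4 is brominated at its only methyl group (NBS, AIBN) to 2-(trimethylsilyl)ethyl 3-bromo-5-(bromomethyl)-4-methoxybenzoate F5.
  - Alane 13 is coupled with F5 at room temperature [Pd(PPh3)4, THF]. Only the benzylic C–Br bond should react, giving the aryl bromide F6.
  - Stille hydroxymethylation of F6 with Bu3SnCH2OH [Pd(PPh3)4, dioxane, 100 °C] gives the benzylic alcohol F7.
  - Appel bromination of F7 (CBr4, PPh3, CH2Cl2, 0 °C) gives 14.

3. Step 5.
- Risk: the ruthenium carbene may engage the alkyne (enyne metathesis). The exchange may also stall at the ethylidene-transfer stage instead of funnelling to the isopropylidene product.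
- Fallback (sets out from 8, comes back at 10): metathesis is replaced by cleavage and olefination. Lemieux–Johnson cleavage of the terminal alkene of 8 (OsO4 cat., NaIO4, 2,6-lutidine, dioxane–water) gives (S)-3-(tert-butyldimethylsilyloxy)-5-(trimethylsilyl)pent-4-ynal F8. Wittig olefination with isopropylidenetriphenylphosphorane (from isopropyltriphenylphosphonium iodide and n-BuLi, THF, −78 °C to rt) gives 10.

Further compounds
F1 | step 8 | tert-butyl{[(1E,3S)-1-iodo-2,6-dimethylhepta-1,5-dien-3-yl]oxy}dimethylsilane | I/C=C(\C)[C@@H](O[Si](C)(C)C(C)(C)C)CC=C(C)C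
F2 | step 8 | {3-[(2E)-4-(tert-butyldimethylsilyloxy)-3-methylbut-2-en-1-yl]-2-methoxy-5-{[2-(trimethylsilyl)ethoxy]carbonyl}benzyl}zinc bromide | COc1c(C/C=C(\C)CO[Si](C)(C)C(C)(C)C)cc(C(=O)OCC[Si](C)(C)C)cc1C[Zn]Br
F3 | step 7 | 3-bromo-4-methoxy-5-methylbenzoic acid | COc1c(C)cc(C(=O)O)cc1Br
F4 | step 7 | 2-(trimethylsilyl)ethyl 3-bromo-4-methoxy-5-methylbenzoate | COc1c(C)cc(C(=O)OCC[Si](C)(C)C)cc1Br
F5 | step 7 | 2-(trimethylsilyl)ethyl 3-bromo-5-(bromomethyl)-4-methoxybenzoate | COc1c(CBr)cc(C(=O)OCC[Si](C)(C)C)cc1Br
F6 | step 7 | 2-(trimethylsilyl)ethyl 3-bromo-5-[(2E)-4-(tert-butyldimethylsilyloxy)-3-methylbut-2-en-1-yl]-4-methoxybenzoate | COc1c(Br)cc(C(=O)OCC[Si](C)(C)C)cc1C/C=C(\C)CO[Si](C)(C)C(C)(C)C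
F7 | step 7 | 2-(trimethylsilyl)ethyl 3-[(2E)-4-(tert-butyldimethylsilyloxy)-3-methylbut-2-en-1-yl]-5-(hydroxymethyl)-4-methoxybenzoate | COc1c(CO)cc(C(=O)OCC[Si](C)(C)C)cc1C/C=C(\C)CO[Si](C)(C)C(C)(C)C
F8 | step 5 | (S)-3-(tert-butyldimethylsilyloxy)-5-(trimethylsilyl)pent-4-ynal | C[Si](C)(C)C#C[C@@H](O[Si](C)(C)C(C)(C)C)CC=O
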